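## Structural features

The target is a labdane: a trans-fused decalin (ring A = C1–C5, C10; ring B = C5–C10) with a gem-dimethyl group on C4, an angular methyl on C10 and a tetrasubstituted C8=C9 alkene carrying a methyl on C8. C9 bears a two-carbon chain (C11–C12) that ends at the β-carbon C13 of a butenolide (C13–C16, the 15,16-olide). Three stereocentres are contiguous: C5 (α-H) sits between the quaternary carbons C4 and C10, and C6 carries an axial β-acetoxy group syn to both the C10 methyl and the β-methyl on C4. The fragile groups are the butenolide (acidic γ-CH2, Michael acceptor, base-labile lactone), the secondary acetate and the tetrasubstituted alkene, which can migrate under acid. The real difficulty is threefold: the C4/C5/C10 array with a trans ring fusion as one enantiomer, the hindered axial oxygen at C6, and placing the alkene exactly between C8 and C9 while attaching the chain to the crowded C9. The key step exploits the fact that C5, with its hydrogen and its bond to the dimethyl-bearing C4, is the isopropenyl-bearing stereocentre of (R)-carvone; the carvone enone maps onto C9 (carbonyl), C8 (with its methyl) and C7, and its ring methylene onto C6. Ring A is then closed by forming C3–C4 from a tertiary radical at C4. The enone that survives this closure later supplies the C6 oxygen, the position of the 8,9-alkene and the handle at C9.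

## Logic of the disconnections

21 is cut at C12–C13, the sp3–sp2 bond between the chain and the lactone ring. This lets the sensitive lactone arrive intact and late in 19, while the other half is the borane 20 obtained from the terminal alkene of 18. The forward step needs a hydroboration that touches only the monosubstituted alkene and a coupling mild enough for the acetate and the lactone.

18 is cut at C9–C11. The two-carbon unit comes from 17 and the ring partner is the enol triflate 16, so the position of the ring alkene is defined by the triflate. The forward coupling has to work at a tetrasubstituted alkenyl triflate flanked by the quaternary C10.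

16 is cut at the C9–O(triflyl) bond together with the C7–H bond, leading back to the enone 14 through the enolate 15. Conjugate hydride addition generates only the C8=C9 enolate, which gives regiocontrol without any deprotonation. The forward step requires 1,4- rather than 1,2-delivery of hydride and survival of the acetate.

14 is cut at the acetyl–O bond to 13, and 13 at the C6–H bond to the ene-dione 12. The C6 stereocentre is thus set by substrate-controlled reduction of a planar carbonyl. The forward reduction must distinguish the C6 from the C9 carbonyl and must deliver hydride to the α-face.

12 is cut at the C6=O bond to 11. The oxygen is introduced by oxidation of the only methylene that is γ to the enone, so no functional group has to be carried through the early steps. The demand is site selectivity against the other allylic C–H bonds.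

11 is cut at the C2–carboxyl bond to 9, and 9 at the ester C–O bond to 8. The carboxyl group is only the activating group of the radical acceptor and is removed without trace. Because it is not β to a carbonyl, the forward step must be a radical decarboxylation, not a thermal one.

8 is cut at C3–C4, which opens ring A and gives 7. This removes one ring and the C4 quaternary centre and leaves a monocyclic carvone derivative. The forward step must generate the C4 radical selectively at the isopropenyl group and close a six-membered ring at a fully substituted carbon.

7 is cut at C1–C10 into 4 and 5. All carbons of ring A other than C4 come from one commercial allylic bromide. The alkylation has to create the quaternary C10 with the new chain anti to the isopropenyl group, since this fixes the trans ring fusion.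

4 is cut at the C10–methyl bond into 1 and 2. The forward step is a kinetic α′-methylation whose new centre need not be controlled, because it is planarised again in the next enolisation.

## Other disconnections considered

Alternative 1: The cut is through C4–C5 and C9–C10 at once, which unravels both rings to the acyclic (E,E)-trienyl butenolide A1. In the forward direction a confined chiral Brønsted acid would protonate C3 of A1, a chair–chair cation–alkene cascade would close rings A and B, and loss of a proton from C7 would give A2.
- In its favour: one catalytic step would create both rings, the ring-fusion stereocentres and the whole carbon skeleton with side chain and lactone, so no cross-coupling would be needed. On skeletal step economy it is clearly better than the chosen plan.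
- Against it here: A2 has no oxygen at C6 and its alkene lies at C7–C8. Allylic oxidation at C6, reduction to the axial alcohol, acetylation and a shift of the alkene to C8–C9 would all follow, in the presence of the base-sensitive lactone. Termination must also choose among protons on C7, C9 and the C8 methyl, and the absolute configuration would rest entirely on the catalyst, with a remote lactone that offers no directing group.
- Comparison: structurally the alternative delivers the skeleton but none of the ring-B functionality, whereas the chosen plan obtains ring B as an enone that already encodes the C6 oxygen, the alkene position and the C9 handle. Mechanistically, a stereospecific cationic cascade is the equal of the radical closure for the trans fusion, but the chosen plan takes its absolute configuration from 1 and not from a catalyst. The alternative is shorter up to the bicycle and probably comparable overall once C6 and the alkene are corrected.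

Alternative 2: The cut is through C4–C5 and C1–C10, so ring A is annulated onto the ring-B enone A3 with 4-methylpent-4-enal A4. In the forward direction iron-hydride conditions of the kind used in the chosen key step would turn A4 into a tertiary radical (the future C4). This would add to C5 of A3 anti to the silyloxy group, and the C10 enolate formed by radical–polar crossover would close onto the aldehyde to give A5.
- In its favour: the step is convergent and forms two C–C bonds, ring A and both ring-fusion centres in one operation. The C6 oxygen is present from the outset, so no late C–H oxidation is needed, and on this point it is better than the chosen plan. The hydrogen-atom-transfer manifold is the same, so in mechanism type it is the equal.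
- Against it here: the oxygen in A5 is 6α, because the radical enters trans to it, so an oxidation/reduction is still required to reach 6β. The C1 hydroxyl is superfluous and costs a deoxygenation, and the C8 methyl is missing and has to be added by alkylation. The ring fusion would be set by the preference of the aldol transition state, not by an existing quaternary centre, and enantiopure A3 would have to be made.
- Comparison: structurally the alternative leaves three corrections (C1, C6, C8) against one removable group (the C2 carboxyl) in the chosen plan. Mechanistically, its first bond is an intermolecular addition of a tertiary radical to a substituted enone, less favourable entropically than the intramolecular closure of 7. One convergent step replaces three linear ones, which is better, but the corrections would be expected to use up that gain.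

Alternative 3: The cut is through C9–C10 only, so ring B is closed from the monocyclic dienone A6, which already carries the side chain and the lactone. In the forward direction a confined chiral Brønsted acid would protonate the enone oxygen, the C8=C9 alkene would attack C10 through C9, and the C8 cation would lose a proton from C7. Ketonisation would then set C5 and give A7.
- In its favour: A6 would come from an achiral trimethylcyclohexenyl ring-A unit and a simple side chain. A7 contains every carbon of the target and the C6 oxygen as a ketone, so only an alkene shift, a reduction and an acetylation remain. On step economy it is the best of the four plans, and reduction of the C6 ketone from the α-face would give the 6β-alcohol on the same grounds as in the chosen plan (equal).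
- Against it here: an unactivated trisubstituted alkene would have to attack a tetrasubstituted, weakly electrophilic enone β-carbon and create the quaternary C10 enantioselectively under counter-anion control, which is demanding. Under acid the skipped alkene of A6 could move into conjugation and open a Nazarov-type path. Three stereocentres (C5, C9, C10) would depend on one catalyst-controlled event and a later protonation, and the deconjugation of the 7-en-6-one to the 8,9-alkene would have to be done beside the lactone.
- Comparison: structurally the alternative buys ring A and makes ring B, the reverse of the chosen plan. Mechanistically it is a polar closure with catalyst-derived absolute configuration, against a radical closure whose relative and absolute configuration are fixed by 1 and one alkylation. The alternative is shorter; the chosen plan is the more secure in stereochemistry.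

Key step: step 3

Remark on the chemistry: the target is read as (5S,6R,10S), that is 5α-H, 10β-methyl and axial 6β-acetoxy; labdane numbering is used throughout; the ester left by the acrylate acceptor cannot be lost by hydrolysis and heating alone, so the route removes it by a Barton reductive decarboxylation; 17 and 19 are taken to be commercial.

## Route

Step 1
Reactants: 1 (R)-carvone; 2 iodomethane
Product: 4 (5R)-2,6-dimethyl-5-(prop-1-en-2-yl)cyclohex-2-en-1-one (6-methylcarvone; both C6 epimers), via carvone lithium dienolate 3 (not isolated)
Conditions: LiN(i-Pr)2 (LDA), THF, −78 °C; then 2, −78 → 0 °C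
Reagents that add atoms: none
Why: Kinetic deprotonation of the cross-conjugated enone at the α′-methylene (the future C10) followed by SN2 methylation (enolate alkylation); the new centre is left uncontrolled because step 2 planarises it again.

Step 2
Reactants: 4 6-methylcarvone; 5 ethyl 2-(bromomethyl)prop-2-enoate
Product: 7 ethyl 2-{[(1S,6S)-1,3-dimethyl-2-oxo-6-(prop-1-en-2-yl)cyclohex-3-en-1-yl]methyl}prop-2-enoate (new chain trans to isopropenyl), via 6-methylcarvone lithium dienolate 6 (not isolated)
Conditions: LiN(i-Pr)2 (LDA), THF, −78 °C; then 5, DMPU, −78 → −20 °C
Reagents that add atoms: none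
Why: Second kinetic α′-enolisation and enolate allylation (SN2 or SN2′ on the bromomethyl acrylate lead to the same product); the electrophile should approach the enolate face anti to the adjacent isopropenyl group, which sets C10 with the methyl cis and the chain trans to C4.

Step 3
Reactants: 7 the carvone-derived acrylate
Product: 8 ethyl 4,4,8,10-tetramethyl-9-oxo-trans-decal-7-ene-2-carboxylate (target numbering; 5α-H; 10β-methyl; both C2 epimers)
Conditions: Fe(acac)3 (30 mol%), PhSiH3, EtOH/ethylene glycol, 60 °C
Reagents that add atoms: none
Why: An iron hydride formed from Fe(acac)3 and PhSiH3 should transfer a hydrogen atom to the CH2 terminus of the isopropenyl group, giving the tertiary C4 radical with both methyls in place. This nucleophilic radical adds to the unsubstituted terminus (C3) of the tethered acrylate, and the resulting α-ester radical at C2 is reduced by divalent iron to the enolate, which ethanol protonates while trivalent iron is regenerated. The closest known reaction type is the iron-hydride hydrogen-atom-transfer reductive coupling of alkenes with acrylates (a Giese-type addition), here in intramolecular form. Ring A closes in the 6-endo-trig mode; the 5-exo alternative would require attack at the substituted, polarity-mismatched internal acrylate carbon and would leave an unstabilised primary radical. The only new stereocentre, C2, is not controlled and is erased in step 5. The trans ring fusion is not made here but inherited from C5 (from 1) and C10 (from step 2), whose trans-diequatorial substituents place the radical and the acceptor within reach. The step needs hydrogen-atom transfer to the isopropenyl group in preference to the acrylate and the enone; this is secured because the isopropenyl group is the most electron-rich and least hindered alkene, while the enone alkene is trisubstituted, conjugated and geometrically out of reach of the C4 radical. Ring closure must also outrun reduction of the tertiary radical, which the intramolecular, polarity-matched addition favours.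

Step 4
Reactants: 8 the bicyclic keto ester
Product: 9 4,4,8,10-tetramethyl-9-oxo-trans-decal-7-ene-2-carboxylic acid (both C2 epimers)
Conditions: LiOH·H2O, THF/MeOH/H2O, rt; then aq. HCl
Reagents that add atoms: lithium hydroxide, [Li+].[OH-]
Why: Saponification of an unhindered secondary ethyl ester; C10 is quaternary and C5 is not acidic in the enone, so no stereocentre that matters is exposed to base.

Step 5
Reactants: 9 the carboxylic acid
Product: 11 4,4,8,10-tetramethyl-trans-decal-7-en-9-one [(4aS,8aS)-2,5,5,8a-tetramethyl-4a,5,6,7,8,8a-hexahydronaphthalen-1(4H)-one], via Barton thiohydroxamate ester 10 (not isolated)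
Conditions: N-hydroxypyridine-2-thione, DCC, DMAP (cat.), CH2Cl2, 0 °C → rt, dark; then t-BuSH, hν (tungsten lamp), rt
Reagents that add atoms: none
Why: Barton reductive decarboxylation: homolysis of the thiohydroxamate ester, loss of CO2 and hydrogen transfer from the thiol to the secondary C2 radical, which also removes the C2 epimer mixture. A radical method is needed because this carboxyl group has no β-carbonyl and would not be lost thermally.

Step 6
Reactants: 11 the bicyclic enone
Product: 12 4,4,8,10-tetramethyl-trans-decal-7-ene-6,9-dione (5α-H; 10β-methyl)
Conditions: Rh2(cap)4 (cap = caprolactamate; 1 mol%), t-BuOOH, 1,2-dichloroethane, 40 °C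
Reagents that add atoms: tert-butyl hydroperoxide, CC(C)(C)OO
Why: Allylic (γ) C–H oxidation of a conjugated enone to the 1,4-ene-dione; C6 is the only methylene that is both allylic and vinylogously activated, and C10 is quaternary so no α′ site competes. The neutral conditions should leave C5, now α to a carbonyl, in its more stable trans-fused configuration.

Step 7
Reactants: 12 the ene-dione
Product: 13 6β-hydroxy-4,4,8,10-tetramethyl-trans-decal-7-en-9-one
Conditions: NaBH4, CeCl3·7H2O, MeOH, −78 °C
Reagents that add atoms: none
Why: Luche 1,2-reduction; the C6 carbonyl (flanked by a CH and a vinylic CH) is less shielded than the C9 carbonyl (flanked by the quaternary C10 and the methyl-bearing C8) and should react first. Hydride should enter from the α-face, away from the axial C10 methyl and the β-methyl on C4, giving the 6β-alcohol.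

Step 8
Reactants: 13 the 6β-hydroxy enone
Product: 14 6β-acetoxy-4,4,8,10-tetramethyl-trans-decal-7-en-9-one
Conditions: Ac2O, DMAP, Et3N, CH2Cl2, rt → 40 °C
Reagents that add atoms: acetic anhydride, CC(=O)OC(C)=O
Why: DMAP-catalysed acylation of a hindered secondary allylic alcohol, with no change at any stereocentre; acetylating here keeps the final, lactone-bearing compound free of protecting-group steps.

Step 9
Reactants: 14 the 6β-acetoxy enone
Product: 16 6β-acetoxy-4,4,8,10-tetramethyl-trans-decal-8-en-9-yl trifluoromethanesulfonate, via lithium enolate 15 (not isolated)
Conditions: LiBH(s-Bu)3 (L-Selectride, 1.05 equiv), THF, −78 °C; then PhNTf2, −78 → 0 °C; aq. NH4Cl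
Reagents that add atoms: N-phenylbis(trifluoromethanesulfonimide), O=S(=O)(N(c1ccccc1)S(=O)(=O)C(F)(F)F)C(F)(F)F
Why: Conjugate (1,4) reduction of the α-methyl enone by the bulky borohydride gives only the C8=C9 enolate, which is trapped on oxygen (reductive enol triflation); this fixes the alkene between C8 and C9. One equivalent of hydride at −78 °C should spare the acetate, and the leaving group on C6 is not β to the enolate carbon, so it cannot be eliminated.

Step 10
Reactants: 16 the enol triflate; 17 tributyl(vinyl)stannane
Product: 18 6β-acetoxy-13,14,15,16-tetranorlabda-8,11-diene (the 9-vinyl compound)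
Conditions: Pd(PPh3)4 (5 mol%), LiCl, THF, 65 °C
Reagents that add atoms: none
Why: Stille coupling: oxidative addition of zerovalent palladium into the alkenyl C9–O triflate bond, chloride-assisted transmetalation from tin and reductive elimination form C9–C11. The acetate on C6 is homoallylic, not allylic, so it cannot ionise on palladium.

Step 11
Reactants: 18 the 9-vinyl diene; 19 4-bromofuran-2(5H)-one
Product: 21 6β-acetoxylabda-8,13-dien-15,16-olide (5S,6R,10S), via alkyl-9-BBN borane 20 (not isolated)
Conditions: 9-BBN, THF, 0 °C → rt; then 19, PdCl2(dppf) (5 mol%), aq. K3PO4, DMF, rt → 45 °C
Reagents that add atoms: none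
Why: Anti-Markovnikov hydroboration of the monosubstituted alkene by the bulky borane (the tetrasubstituted alkene and the acetate do not react), then B-alkyl Suzuki–Miyaura coupling with the vinylogous acyl bromide to form C12–C13. Phosphate near room temperature should be mild enough for the hindered acetate and the lactone.

## Compound list

1 | (R)-carvone, (5R)-2-methyl-5-(prop-1-en-2-yl)cyclohex-2-en-1-one | CC(=C)[C@@H]1CC=C(C)C(=O)C1 | starting material
2 | iodomethane | CI | starting material
3 | lithium cross-conjugated dienolate of 1 (O–C1=C6, C2=C3) | CC(=C)[C@@H]1CC=C(C)C(O[Li])=C1 | intermediate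
4 | (5R)-2,6-dimethyl-5-(prop-1-en-2-yl)cyclohex-2-en-1-one, both C6 epimers | CC(=C)[C@@H]1CC=C(C)C(=O)C1C | intermediate
5 | ethyl 2-(bromomethyl)prop-2-enoate | C=C(CBr)C(=O)OCC | starting material
6 | lithium cross-conjugated dienolate of 4 (O–C1=C6, C2=C3) | CC(=C)[C@@H]1CC=C(C)C(O[Li])=C1C | intermediate
7 | ethyl 2-{[(1S,6S)-1,3-dimethyl-2-oxo-6-(prop-1-en-2-yl)cyclohex-3-en-1-yl]methyl}prop-2-enoate | C1C=C(C)C(=O)[C@@](C)(CC(=C)C(=O)OCC)[C@@H]1C(C)=C | intermediate
8 | ethyl 4,4,8,10-tetramethyl-9-oxo-trans-decal-7-ene-2-carboxylate (5α-H, 10β-methyl, both C2 epimers) | C1C=C(C)C(=O)[C@@]2(C)CC(C(=O)OCC)CC(C)(C)[C@H]12 | intermediate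
9 | 4,4,8,10-tetramethyl-9-oxo-trans-decal-7-ene-2-carboxylic acid (both C2 epimers) | C1C=C(C)C(=O)[C@@]2(C)CC(C(=O)O)CC(C)(C)[C@H]12 | intermediate
10 | 2-thioxopyridin-1(2H)-yl ester of 9 (Barton ester) | C1C=C(C)C(=O)[C@@]2(C)CC(C(=O)ON3C=CC=CC3=S)CC(C)(C)[C@H]12 | intermediate
11 | 4,4,8,10-tetramethyl-trans-decal-7-en-9-one, (4aS,8aS)-2,5,5,8a-tetramethyl-4a,5,6,7,8,8a-hexahydronaphthalen-1(4H)-one | C1C=C(C)C(=O)[C@@]2(C)CCCC(C)(C)[C@H]12 | intermediate
12 | 4,4,8,10-tetramethyl-trans-decal-7-ene-6,9-dione (5α-H, 10β-methyl) | O=C1C=C(C)C(=O)[C@@]2(C)CCCC(C)(C)[C@H]12 | intermediate
13 | 6β-hydroxy-4,4,8,10-tetramethyl-trans-decal-7-en-9-one | O[C@@H]1C=C(C)C(=O)[C@@]2(C)CCCC(C)(C)[C@H]12 | intermediate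
14 | 6β-acetoxy-4,4,8,10-tetramethyl-trans-decal-7-en-9-one | CC(=O)O[C@@H]1C=C(C)C(=O)[C@@]2(C)CCCC(C)(C)[C@H]12 | intermediate
15 | lithium 6β-acetoxy-4,4,8,10-tetramethyl-trans-decal-8-en-9-olate | CC(=O)O[C@@H]1CC(C)=C(O[Li])[C@@]2(C)CCCC(C)(C)[C@H]12 | intermediate
16 | 6β-acetoxy-4,4,8,10-tetramethyl-trans-decal-8-en-9-yl trifluoromethanesulfonate | CC(=O)O[C@@H]1CC(C)=C(OS(=O)(=O)C(F)(F)F)[C@@]2(C)CCCC(C)(C)[C@H]12 | intermediate
17 | tributyl(vinyl)stannane | C=C[Sn](CCCC)(CCCC)CCCC | starting material
18 | 6β-acetoxy-13,14,15,16-tetranorlabda-8,11-diene (9-vinyl compound) | CC(=O)O[C@@H]1CC(C)=C(C=C)[C@@]2(C)CCCC(C)(C)[C@H]12 | intermediate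
19 | 4-bromofuran-2(5H)-one | O=C1C=C(Br)CO1 | starting material
20 | 6β-acetoxy-12-(9-borabicyclo[3.3.1]nonan-9-yl)-13,14,15,16-tetranorlabd-8-ene | CC(=O)O[C@@H]1CC(C)=C(CCB2C3CCCC2CCC3)[C@@]2(C)CCCC(C)(C)[C@H]12 | intermediate
21 | 6β-acetoxylabda-8,13-dien-15,16-olide, (5S,6R,10S) | CC(=O)O[C@@H]1CC(C)=C(CCC2=CC(=O)OC2)[C@@]2(C)CCCC(C)(C)[C@H]12 | target

## Step count and least certain steps

Total step count: 11. Longest linear sequence: 11 steps from 1; the partners 2, 5, 17 and 19 are purchased.

**Step 3 (key step).** The most likely failure is quenching of the tertiary C4 radical before it cyclises (net hydrogenation of the isopropenyl group), or hydrogen-atom transfer to the acrylate. The 6-endo closure next to the quaternary C10 is sterically slowed, while hydride is present throughout. The fallback sets out from 7. Markovnikov addition of HCl (HCl gas, CH2Cl2, −30 °C) to the isopropenyl group gives the tertiary chloride ethyl 2-{[(1S,6R)-6-(2-chloropropan-2-yl)-1,3-dimethyl-2-oxocyclohex-3-en-1-yl]methyl}prop-2-enoate F1. A tin hydride chain (Bu3SnH, AIBN, benzene, 80 °C, slow addition) then generates the same C4 radical at a hydride concentration kept low enough for ring closure to win. The α-ester radical takes hydrogen from the stannane, and the route is rejoined at 8.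

**Step 6.** The most likely failure is slow or unselective C–H oxidation, with attack at the C8 methyl or epoxidation, because C6 is shielded by the neighbouring gem-dimethyl carbon. The fallback sets out from 11. Since C10 is quaternary, LiN(i-Pr)2 can remove only a C6 proton, and Me3SiCl gives the silyl dienol ether 9-(trimethylsilyloxy)-4,4,8,10-tetramethyl-trans-decala-6,8-diene F2. mCPBA (vinylogous Rubottom oxidation at the distal alkene) and mild acid work-up give 6-hydroxy-4,4,8,10-tetramethyl-trans-decal-7-en-9-one F3 as either C6 epimer. Dess–Martin oxidation returns to 12.

**Step 7.** The most likely failure is competing conjugate delivery of hydride to the electron-poor ene-dione alkene, together with loss of site selectivity between the two carbonyl groups. The fallback sets out from 12 and comes back at 16.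
- Zn in AcOH carries out the conjugate reduction deliberately and gives 4,4,8,10-tetramethyl-trans-decalin-6,9-dione F4 (C8 epimers).
- NaBH4 in MeOH at −40 °C should reduce the less hindered C6 carbonyl of this saturated 1,4-dione from the α-face, giving 6β-hydroxy-4,4,8,10-tetramethyl-trans-decalin-9-one F5.
- Ac2O/DMAP gives 6β-acetoxy-4,4,8,10-tetramethyl-trans-decalin-9-one F6.
- Tf2O with 2,6-di-tert-butyl-4-methylpyridine in CH2Cl2 forms the enol triflate at the only enolisable position, C8, and the route is rejoined at 16 without steps 8 and 9.

**Step 9.** The most likely failure is cleavage of the acetate by the borohydride or acyl transfer from O6 to the enolate, since a basic hydride and a lithium enolate are present beside an ester. The fallback sets out from 14. Neutral 1,4-hydrosilylation (Et3SiH, RhCl(PPh3)3 cat., benzene, 50 °C) gives the silyl enol ether 6β-acetoxy-9-(triethylsilyloxy)-4,4,8,10-tetramethyl-trans-decal-8-ene F7. CsF and PhNTf2 in DME convert it into the triflate, rejoining at 16.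

**Step 11.** The most likely failure is base-induced decomposition of the bromobutenolide or hydrolysis of the acetate during a slow alkylborane transmetalation, because aqueous phosphate and a base-labile lactone share the flask. The fallback sets out from 18.
- Hydroboration with 9-BBN (through 20) and oxidation with NaBO3·4H2O give 6β-acetoxy-13,14,15,16-tetranorlabd-8-en-12-ol F8.
- I2, PPh3 and imidazole give 6β-acetoxy-12-iodo-13,14,15,16-tetranorlabd-8-ene F9.
- Zinc insertion (Zn, LiCl, THF) gives (6β-acetoxy-13,14,15,16-tetranorlabd-8-en-12-yl)zinc iodide F10.
- Base-free Negishi coupling with 19 (Pd2(dba)3, SPhos, THF, rt) returns to 21.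

## Further compounds

F1 | step 3 | ethyl 2-{[(1S,6R)-6-(2-chloropropan-2-yl)-1,3-dimethyl-2-oxocyclohex-3-en-1-yl]methyl}prop-2-enoate | C1C=C(C)C(=O)[C@@](C)(CC(=C)C(=O)OCC)[C@@H]1C(C)(C)Cl
F2 | step 6 | 9-(trimethylsilyloxy)-4,4,8,10-tetramethyl-trans-decala-6,8-diene | C1=CC(C)=C(O[Si](C)(C)C)[C@@]2(C)CCCC(C)(C)[C@H]12
F3 | step 6 | 6-hydroxy-4,4,8,10-tetramethyl-trans-decal-7-en-9-one (C6 epimers) | OC1C=C(C)C(=O)[C@@]2(C)CCCC(C)(C)[C@H]12
F4 | step 7 | 4,4,8,10-tetramethyl-trans-decalin-6,9-dione (C8 epimers) | O=C1CC(C)C(=O)[C@@]2(C)CCCC(C)(C)[C@H]12
F5 | step 7 | 6β-hydroxy-4,4,8,10-tetramethyl-trans-decalin-9-one (C8 epimers) | O[C@@H]1CC(C)C(=O)[C@@]2(C)CCCC(C)(C)[C@H]12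
F6 | step 7 | 6β-acetoxy-4,4,8,10-tetramethyl-trans-decalin-9-one (C8 epimers) | CC(=O)O[C@@H]1CC(C)C(=O)[C@@]2(C)CCCC(C)(C)[C@H]12
F7 | step 9 | 6β-acetoxy-9-(triethylsilyloxy)-4,4,8,10-tetramethyl-trans-decal-8-ene | CC(=O)O[C@@H]1CC(C)=C(O[Si](CC)(CC)CC)[C@@]2(C)CCCC(C)(C)[C@H]12
F8 | step 11 | 6β-acetoxy-13,14,15,16-tetranorlabd-8-en-12-ol | CC(=O)O[C@@H]1CC(C)=C(CCO)[C@@]2(C)CCCC(C)(C)[C@H]12
F9 | step 11 | 6β-acetoxy-12-iodo-13,14,15,16-tetranorlabd-8-ene | CC(=O)O[C@@H]1CC(C)=C(CCI)[C@@]2(C)CCCC(C)(C)[C@H]12
F10 | step 11 | (6β-acetoxy-13,14,15,16-tetranorlabd-8-en-12-yl)zinc iodide | CC(=O)O[C@@H]1CC(C)=C(CC[Zn]I)[C@@]2(C)CCCC(C)(C)[C@H]12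
A1 | alternative 1 | 4-[(3E,7E)-4,8,12-trimethyltrideca-3,7,11-trien-1-yl]furan-2(5H)-one | CC(C)=CCC/C(C)=C/CC/C(C)=C/CCC1=CC(=O)OC1
A2 | alternative 1 | labda-7,13-dien-15,16-olide (5α-H, 9α-H, 10β-methyl) | C1C=C(C)[C@H](CCC2=CC(=O)OC2)[C@@]2(C)CCCC(C)(C)[C@H]12
A3 | alternative 2 | (S)-4-(tert-butyldimethylsilyloxy)-2-methylcyclohex-2-en-1-one | CC(C)(C)[Si](C)(C)O[C@H]1CCC(=O)C(C)=C1
A4 | alternative 2 | 4-methylpent-4-enal | CC(=C)CCC=O
A5 | alternative 2 | trans-fused 1-hydroxy-6α-(tert-butyldimethylsilyloxy)-4,4,10-trimethyldecal-9-one (C1 carbinol undefined) | CC(C)(C)[Si](C)(C)O[C@H]1CCC(=O)[C@@]2(C)C(O)CCC(C)(C)[C@H]12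
A6 | alternative 3 | 4-[(3E)-4-methyl-6-oxo-6-(2,6,6-trimethylcyclohex-1-en-1-yl)hex-3-en-1-yl]furan-2(5H)-one | CC1=C(C(=O)C/C(C)=C/CCC2=CC(=O)OC2)C(C)(C)CCC1
A7 | alternative 3 | 6-oxolabda-7,13-dien-15,16-olide (5α-H, 9α-H, 10β-methyl) | O=C1C=C(C)[C@H](CCC2=CC(=O)OC2)[C@@]2(C)CCCC(C)(C)[C@H]12
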